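**Plan**

- Feature used: ring C (O–C7–C8, fused to ring B at C3'–C4') is a trans-2-aryl-2,3-dihydrobenzofuran whose oxygen on C4' lies ortho to the C5' methoxy group and para to C1'. It is the formal [3+2] adduct of an (E)-alkene C7=C8 with the O=C4'–C3'(H) unit of a 2-methoxy-para-quinone 4-imine whose nitrogen marks C1'.
- Cuts, in retrosynthetic order: both primary alcohols back to a C9 pivalate and a C9' methyl ester; C1'–C7' back to an arylamine and methyl acrylate; then C8–C3' and O–C7 together, back to (E)-3,4,5-trimethoxycinnamyl pivalate and the N-tosyl quinone monoimine.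
- Forward: the alkene (three steps from 3,4,5-trimethoxycinnamic acid) and the quinone monoimine (three steps from 2-methoxy-4-nitrophenol) are joined, and ring C, the only ring made, closes in the same acid-catalysed step. N–S cleavage, diazotisation/Heck–Matsuda coupling and one i-Bu2AlH reduction finish the chain and free both alcohols.
- Stereochemistry: C8 (S) is set by a chiral BINOL-derived phosphoric acid in the C8–C3' bond formation, C7 (R) by ring closure trans to the C8 substituent, and the 7'E alkene by syn-insertion/syn-β-hydride elimination in the Heck–Matsuda step.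

Key step: step 7

Assumption: the sense of induction of the (R)-configured acid is assigned by analogy with related quinone-monoimine cycloadditions; should it favour the (7S,8R) series, the (S)-acid is used and nothing else changes.

**Route**

Step 1
Reactants: 1 (E)-3,4,5-trimethoxycinnamic acid
Product: 2 methyl (E)-3-(3,4,5-trimethoxyphenyl)prop-2-enoate
Conditions: MeOH, H2SO4 (cat.), reflux
Reagents that add atoms: methanol, CO
Why: Fischer esterification in excess methanol gives the ester that i-Bu2AlH reduces cleanly, and the (E)-alkene is not affected.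

Step 2
Reactants: 2 methyl (E)-3-(3,4,5-trimethoxyphenyl)prop-2-enoate
Product: 3 (E)-3-(3,4,5-trimethoxyphenyl)prop-2-en-1-ol
Conditions: i-Bu2AlH (2.5 equiv), CH2Cl2, −78 °C; aq. potassium sodium tartrate
Reagents that add atoms: none
Why: i-Bu2AlH reduces α,β-unsaturated esters in a 1,2-sense to the allylic alcohol at low temperature, without conjugate reduction or loss of the (E)-geometry.

Step 3
Reactants: 3 (E)-3-(3,4,5-trimethoxyphenyl)prop-2-en-1-ol
Product: 4 (E)-3-(3,4,5-trimethoxyphenyl)allyl pivalate
Conditions: PivCl, pyridine, DMAP (cat.), CH2Cl2, 0 °C → rt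
Reagents that add atoms: pivaloyl chloride, CC(C)(C)C(=O)Cl
Why: DMAP-catalysed acylation of the primary allylic alcohol gives a hindered ester that should be inert to Brønsted acid, to SmI2 at low temperature, to carbonate and to palladium, yet is cleaved by i-Bu2AlH in the last step.

Step 4
Reactants: 5 2-methoxy-4-nitrophenol
Product: 6 4-amino-2-methoxyphenol
Conditions: H2 (1 atm), Pd/C (10 %), MeOH, rt; filtered and used at once
Reagents that add atoms: none
Why: Catalytic hydrogenation of a nitroarene over palladium gives the aminophenol with water as the only by-product, and the air-sensitive product is taken on directly.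

Step 5
Reactants: 6 4-amino-2-methoxyphenol
Product: 7 N-(4-hydroxy-3-methoxyphenyl)-4-methylbenzenesulfonamide
Conditions: TsCl (1.0 equiv), pyridine, CH2Cl2, 0 °C
Reagents that add atoms: 4-methylbenzenesulfonyl chloride, Cc1ccc(S(=O)(=O)Cl)cc1
Why: Under pyridine the aniline nitrogen is far more nucleophilic than the un-ionised phenol, so one equivalent of sulfonyl chloride should give chemoselective N-sulfonylation.

Step 6
Reactants: 7 N-(4-hydroxy-3-methoxyphenyl)-4-methylbenzenesulfonamide
Product: 8 N-(3-methoxy-4-oxocyclohexa-2,5-dien-1-ylidene)-4-methylbenzenesulfonamide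
Conditions: PhI(OAc)2 (1.05 equiv), CH2Cl2, 0 °C → rt
Reagents that add atoms: none
Why: Two-electron oxidation of a para-sulfonamidophenol by trivalent iodine (ligand exchange at the phenol oxygen, then loss of iodobenzene and acetate) is the standard way to N-sulfonyl quinone monoimines, and the aprotic solvent prevents ketal formation.

Step 7
Reactants: 4 (E)-3-(3,4,5-trimethoxyphenyl)allyl pivalate; 8 N-(3-methoxy-4-oxocyclohexa-2,5-dien-1-ylidene)-4-methylbenzenesulfonamide
Product: 9 [(2R,3S)-7-methoxy-5-(4-methylbenzenesulfonamido)-2-(3,4,5-trimethoxyphenyl)-2,3-dihydro-1-benzofuran-3-yl]methyl 2,2-dimethylpropanoate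
Conditions: (R)-3,3'-bis(2,4,6-triisopropylphenyl)-1,1'-binaphthyl-2,2'-diyl hydrogen phosphate (10 mol %), 4 Å MS, CH2Cl2, −20 → 0 °C
Reagents that add atoms: none
Why: Proposed new method: the phosphoric acid hydrogen-bonds to the sulfonyl imine of 8, alkene carbon C8 of 4 adds to the only unsubstituted carbon β to the imine (the one next to the carbonyl, the future C3'), the adduct tautomerises to a para-sulfonamidophenol, and its oxygen captures the benzylic C7 cation, so that C8–C3' and O–C7 form in one operation. The closest known reaction types are the BF3-promoted formal [3+2] cycloaddition of 2-alkoxy N-sulfonyl quinone monoimines with (E)-propenylarenes, which gives trans-2-aryl-7-alkoxy-5-sulfonamido-2,3-dihydrobenzofurans, and the chiral-phosphoric-acid [3+2] cycloaddition of N-sulfonyl quinone monoimines with enamides, vinylindoles and hydroxystyrenes; new here is the enantioselective use of a cinnamyl ester that offers the catalyst no hydrogen-bond donor. Ring C closes by 5-exo-trig attack of the phenol oxygen on C7, the cation being written as its para-methoxy-stabilised quinoid oxocarbenium form. C8 is set in the C–C bond-forming event, in which the phosphate, hydrogen-bonded to the imine nitrogen and ion-paired with the developing C7 cation between the two triisopropylphenyl groups, selects the alkene face; C7 follows from closure anti to the C8 pivaloyloxymethyl group, favoured kinetically by the (E)-alkene and thermodynamically because the benzylic C–O bond is reversible under acid, which gives the trans ring. The step needs regioselectivity on the quinone and O- over N-closure: the methoxy group occupies and deactivates the other β-carbon of the imine and ends at C5', the acid binds the more basic imine (a vinylogous imidate) and not the carbonyl, and only the oxygen is ortho to the new bond, the nitrogen being para and remaining as the C1' handle. The pivalate lowers the nucleophilicity of the alkene only inductively and is inert to the acid, and the molecular sieves keep the imine from hydrolysing.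

Step 8
Reactants: 9 [(2R,3S)-7-methoxy-5-(4-methylbenzenesulfonamido)-2-(3,4,5-trimethoxyphenyl)-2,3-dihydro-1-benzofuran-3-yl]methyl 2,2-dimethylpropanoate
Product: 12 [(2R,3S)-5-amino-7-methoxy-2-(3,4,5-trimethoxyphenyl)-2,3-dihydro-1-benzofuran-3-yl]methyl 2,2-dimethylpropanoate, via N-trifluoroacetyl sulfonamide 10 (not isolated), via trifluoroacetanilide 11 (not isolated)
Conditions: (CF3CO)2O, pyridine, CH2Cl2, 0 °C; evaporate; SmI2 (2.5 equiv), THF, −78 °C; then K2CO3, MeOH–H2O, rt
Reagents that add atoms: none
Why: N-Trifluoroacetylation turns the acidic N–H sulfonamide, which would otherwise be deprotonated and resist electron transfer, into an N-acyl sulfonamide whose N–S bond is cleaved by single-electron transfer from SmI2 already at −78 °C (where the pivalate and the benzylic ether are inert), and the resulting trifluoroacetanilide is hydrolysed by mild carbonate without touching the pivalate or the stereocentres.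

Step 9
Reactants: 12 [(2R,3S)-5-amino-7-methoxy-2-(3,4,5-trimethoxyphenyl)-2,3-dihydro-1-benzofuran-3-yl]methyl 2,2-dimethylpropanoate; 13 methyl acrylate
Product: 15 methyl (E)-3-[(2R,3S)-3-[(2,2-dimethylpropanoyloxy)methyl]-7-methoxy-2-(3,4,5-trimethoxyphenyl)-2,3-dihydro-1-benzofuran-5-yl]prop-2-enoate, via arenediazonium methanesulfonate 14 (not isolated)
Conditions: t-BuONO (1.2 equiv), MeSO3H (1.1 equiv), MeCN, 0 °C; then 13 (3 equiv), NaOAc (2 equiv), Pd(OAc)2 (5 mol %), rt
Reagents that add atoms: none
Why: One-pot diazotisation and acetate-buffered Heck–Matsuda coupling, in which zerovalent palladium formed in situ from Pd(OAc)2 inserts into the C–N2 bond of the para-oxygenated diazonium ion, and syn-carbopalladation of the acrylate at its terminal carbon followed by syn-β-hydride elimination gives the (E)-enoate at room temperature without phosphine.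

Step 10
Reactants: 15 methyl (E)-3-[(2R,3S)-3-[(2,2-dimethylpropanoyloxy)methyl]-7-methoxy-2-(3,4,5-trimethoxyphenyl)-2,3-dihydro-1-benzofuran-5-yl]prop-2-enoate
Product: 16 (−)-(7R,8S,7'E)-3,4,5,5'-tetramethoxy-4',7-epoxy-8,3'-neolign-7'-ene-9,9'-diol
Conditions: i-Bu2AlH (6 equiv), CH2Cl2, −78 → 0 °C; aq. potassium sodium tartrate
Reagents that add atoms: none
Why: i-Bu2AlH reduces the enoate in a 1,2-sense to the allylic alcohol and the pivalate to the C9 alcohol in one operation, leaving the alkene geometry, the benzylic ether and both stereocentres untouched.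

**Compound list**

1 | (E)-3,4,5-trimethoxycinnamic acid | COc1cc(/C=C/C(=O)O)cc(OC)c1OC | starting material
2 | methyl (E)-3-(3,4,5-trimethoxyphenyl)prop-2-enoate | COC(=O)/C=C/c1cc(OC)c(OC)c(OC)c1 | intermediate
3 | (E)-3-(3,4,5-trimethoxyphenyl)prop-2-en-1-ol | COc1cc(/C=C/CO)cc(OC)c1OC | intermediate
4 | (E)-3-(3,4,5-trimethoxyphenyl)allyl pivalate | COc1cc(/C=C/COC(=O)C(C)(C)C)cc(OC)c1OC | intermediate
5 | 2-methoxy-4-nitrophenol | COc1cc([N+](=O)[O-])ccc1O | starting material
6 | 4-amino-2-methoxyphenol | COc1cc(N)ccc1O | intermediate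
7 | N-(4-hydroxy-3-methoxyphenyl)-4-methylbenzenesulfonamide | COc1cc(NS(=O)(=O)c2ccc(C)cc2)ccc1O | intermediate
8 | N-(3-methoxy-4-oxocyclohexa-2,5-dien-1-ylidene)-4-methylbenzenesulfonamide | COC1=CC(=NS(=O)(=O)c2ccc(C)cc2)C=CC1=O | intermediate
9 | [(2R,3S)-7-methoxy-5-(4-methylbenzenesulfonamido)-2-(3,4,5-trimethoxyphenyl)-2,3-dihydro-1-benzofuran-3-yl]methyl 2,2-dimethylpropanoate (trans) | COc1cc([C@@H]2Oc3c(OC)cc(NS(=O)(=O)c4ccc(C)cc4)cc3[C@H]2COC(=O)C(C)(C)C)cc(OC)c1OC | intermediate
10 | [(2R,3S)-7-methoxy-5-[N-(4-methylbenzenesulfonyl)-2,2,2-trifluoroacetamido]-2-(3,4,5-trimethoxyphenyl)-2,3-dihydro-1-benzofuran-3-yl]methyl 2,2-dimethylpropanoate | COc1cc([C@@H]2Oc3c(OC)cc(N(C(=O)C(F)(F)F)S(=O)(=O)c4ccc(C)cc4)cc3[C@H]2COC(=O)C(C)(C)C)cc(OC)c1OC | intermediate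
11 | [(2R,3S)-7-methoxy-5-(2,2,2-trifluoroacetamido)-2-(3,4,5-trimethoxyphenyl)-2,3-dihydro-1-benzofuran-3-yl]methyl 2,2-dimethylpropanoate | COc1cc([C@@H]2Oc3c(OC)cc(NC(=O)C(F)(F)F)cc3[C@H]2COC(=O)C(C)(C)C)cc(OC)c1OC | intermediate
12 | [(2R,3S)-5-amino-7-methoxy-2-(3,4,5-trimethoxyphenyl)-2,3-dihydro-1-benzofuran-3-yl]methyl 2,2-dimethylpropanoate | COc1cc([C@@H]2Oc3c(OC)cc(N)cc3[C@H]2COC(=O)C(C)(C)C)cc(OC)c1OC | intermediate
13 | methyl acrylate | C=CC(=O)OC | starting material
14 | (2R,3S)-3-[(2,2-dimethylpropanoyloxy)methyl]-7-methoxy-2-(3,4,5-trimethoxyphenyl)-2,3-dihydro-1-benzofuran-5-diazonium methanesulfonate | COc1cc([C@@H]2Oc3c(OC)cc([N+]#N)cc3[C@H]2COC(=O)C(C)(C)C)cc(OC)c1OC.CS(=O)(=O)[O-] | intermediate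
15 | methyl (E)-3-[(2R,3S)-3-[(2,2-dimethylpropanoyloxy)methyl]-7-methoxy-2-(3,4,5-trimethoxyphenyl)-2,3-dihydro-1-benzofuran-5-yl]prop-2-enoate | COc1cc([C@@H]2Oc3c(OC)cc(/C=C/C(=O)OC)cc3[C@H]2COC(=O)C(C)(C)C)cc(OC)c1OC | intermediate
16 | (−)-(7R,8S,7'E)-3,4,5,5'-tetramethoxy-4',7-epoxy-8,3'-neolign-7'-ene-9,9'-diol, i.e. (E)-3-[(2R,3S)-3-(hydroxymethyl)-7-methoxy-2-(3,4,5-trimethoxyphenyl)-2,3-dihydro-1-benzofuran-5-yl]prop-2-en-1-ol | COc1cc([C@@H]2Oc3c(OC)cc(/C=C/CO)cc3[C@H]2CO)cc(OC)c1OC | target

**Step count and risks**

Total steps: 10. Longest linear sequence: 7 steps (steps 1–3 or steps 4–6, then steps 7–10).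

Steps most likely to fail:

1. Step 7 (proposed method). The C–C bond formation may be sluggish because a trimethoxyaryl alkene with an allylic ester is a weak nucleophile, the quinone monoimine may hydrolyse or be reduced before it is intercepted, and facial selectivity may be poor because the alkene has no hydrogen-bond donor for the catalyst. Fallback with known chemistry: setting out from 4 and 8, BF3·OEt2 (1 equiv) in CH2Cl2 at −78 → −20 °C should promote the same formal [3+2] cycloaddition without asymmetric induction and give the racemic trans cycloadduct F1. Its enantiomers are separated by preparative HPLC on a chiral stationary phase (amylose tris(3,5-dimethylphenylcarbamate)), and the (2R,3S)-enantiomer is 9, where the route resumes.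

2. Step 8. The trifluoroacetyl group may be lost before electron transfer, returning the unactivated sulfonamide that SmI2 alone does not cleave, or the pivalate may be partly methanolysed during the carbonate stage. Fallback: setting out from 9, Boc2O with DMAP and Et3N in MeCN gives the isolable N-Boc-N-tosyl anilide F2. Magnesium turnings in MeOH under sonication then cleave the N–S bond to the tert-butyl carbamate F3, and CF3CO2H in CH2Cl2 at 0 °C removes the carbamate to return to 12.

3. Step 9. The para-oxygenated diazonium ion may be consumed before palladium engages it, by azo coupling with unreacted aniline, by reduction to the arene, or by ionisation of the benzylic C7–O bond once ring B has become a good leaving group. Fallback: setting out from 12, the diazonium salt 14 is formed as in step 9 and quenched at 0 °C with aqueous KI (Sandmeyer-type iodination) to the aryl iodide F4. A ligand-free Mizoroki–Heck coupling of this iodide with 13 (Pd(OAc)2, Bu4NCl, NaHCO3, DMF, 80 °C) returns to 15.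

**Further compounds**

F1 | step 7 | racemic trans-[7-methoxy-5-(4-methylbenzenesulfonamido)-2-(3,4,5-trimethoxyphenyl)-2,3-dihydro-1-benzofuran-3-yl]methyl 2,2-dimethylpropanoate (1:1 mixture of 9 and its enantiomer) | COc1cc([C@@H]2Oc3c(OC)cc(NS(=O)(=O)c4ccc(C)cc4)cc3[C@H]2COC(=O)C(C)(C)C)cc(OC)c1OC.COc1cc([C@H]2Oc3c(OC)cc(NS(=O)(=O)c4ccc(C)cc4)cc3[C@@H]2COC(=O)C(C)(C)C)cc(OC)c1OC
F2 | step 8 | [(2R,3S)-5-[N-(tert-butoxycarbonyl)-4-methylbenzenesulfonamido]-7-methoxy-2-(3,4,5-trimethoxyphenyl)-2,3-dihydro-1-benzofuran-3-yl]methyl 2,2-dimethylpropanoate | COc1cc([C@@H]2Oc3c(OC)cc(N(C(=O)OC(C)(C)C)S(=O)(=O)c4ccc(C)cc4)cc3[C@H]2COC(=O)C(C)(C)C)cc(OC)c1OC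
F3 | step 8 | [(2R,3S)-5-[(tert-butoxycarbonyl)amino]-7-methoxy-2-(3,4,5-trimethoxyphenyl)-2,3-dihydro-1-benzofuran-3-yl]methyl 2,2-dimethylpropanoate | COc1cc([C@@H]2Oc3c(OC)cc(NC(=O)OC(C)(C)C)cc3[C@H]2COC(=O)C(C)(C)C)cc(OC)c1OC
F4 | step 9 | [(2R,3S)-5-iodo-7-methoxy-2-(3,4,5-trimethoxyphenyl)-2,3-dihydro-1-benzofuran-3-yl]methyl 2,2-dimethylpropanoate | COc1cc([C@@H]2Oc3c(OC)cc(I)cc3[C@H]2COC(=O)C(C)(C)C)cc(OC)c1OC
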